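**Retrosynthetic overview**

1. The oxirane is added last, by Shi epoxidation of the trisubstituted (E)-alkene of a diene coumarin.
2. The key disconnection is C4–C4a of the coumarin, which opens the pyranone ring to an aryl propiolate. It rests on the benzo ring (C4a, C5–C8, C8a): O1 on C8a, OMe on C8 and O-alkyl on C7 are the oxygen pattern of symmetric 2-methoxyresorcinol. In its monoether the only unsubstituted carbon ortho to the free hydroxyl (the future C4a) lies para to the ether oxygen.
3. The propiolate comes from propiolic acid and the phenol monoether, which is made by Mitsunobu coupling of 2-methoxyresorcinol with the lactone-bearing (E)-allylic alcohol.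
4. That alcohol comes from but-3-yn-1-ol. Zirconium-catalysed carboalumination–hydroxymethylation fixes the (E)-alkene, and iridium-catalysed 2-(methoxycarbonyl)allylation with lactonisation builds the α-methylene-γ-butyrolactone and its stereocentre.
5. Ring order: butyrolactone (step 6), pyranone ring of the coumarin (step 10), oxirane (step 11).

Key step: step 10

Assumption: the sense of induction in step 6 is assigned by analogy with iridium-catalysed couplings of allyl acetate, where the (S)-bisphosphine is taken to give the carbinol geometry needed here; if the 2-(methoxycarbonyl)allyl donor adds to the other aldehyde face, (R)-SEGPHOS is used and nothing else changes.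

**Step 1**
Reactants: 1 but-3-yn-1-ol
Product: 2 1-[(but-3-yn-1-yloxy)methyl]-4-methoxybenzene
Conditions: NaH, 4-methoxybenzyl chloride, Bu4NI (cat.), THF–DMF, 0 °C → rt
Reagents that add atoms: 4-methoxybenzyl chloride, COc1ccc(CCl)cc1
Why: Williamson etherification of the sodium alkoxide gives an ether that tolerates organoaluminium reagents and can later be removed oxidatively beside a silyl ether.

**Step 2**
Reactants: 2 1-[(but-3-yn-1-yloxy)methyl]-4-methoxybenzene
Product: 4 (E)-5-[(4-methoxybenzyl)oxy]-3-methylpent-2-en-1-ol, via alkenyldimethylalane 3 (not isolated)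
Conditions: Me3Al (2.5 equiv), Cp2ZrCl2 (0.25 equiv), CH2Cl2, 0 °C → rt; then (CH2O)n, THF, 0 °C → rt; aq. potassium sodium tartrate
Reagents that add atoms: trimethylaluminium, C[Al](C)C; paraformaldehyde (as formaldehyde), C=O
Why: Negishi zirconium-catalysed carboalumination adds methyl and aluminium syn across the terminal alkyne with methyl on the internal carbon, and hydroxymethylation of alkenylalane 3 proceeds with retention, so only the (E)-trisubstituted alkene should form.

**Step 3**
Reactants: 4 (E)-5-[(4-methoxybenzyl)oxy]-3-methylpent-2-en-1-ol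
Product: 5 (E)-tert-butyl({5-[(4-methoxybenzyl)oxy]-3-methylpent-2-en-1-yl}oxy)dimethylsilane
Conditions: TBSCl, imidazole, CH2Cl2, rt
Reagents that add atoms: tert-butyldimethylsilyl chloride, CC(C)(C)[Si](C)(C)Cl
Why: Standard imidazole-mediated silylation of the primary allylic alcohol installs a group that is inert to DDQ and to the iridium catalysis and is later removed by fluoride without base.

**Step 4**
Reactants: 5 (E)-tert-butyl({5-[(4-methoxybenzyl)oxy]-3-methylpent-2-en-1-yl}oxy)dimethylsilane
Product: 6 (E)-5-[(tert-butyldimethylsilyl)oxy]-3-methylpent-3-en-1-ol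
Conditions: DDQ (1.2 equiv), CH2Cl2–pH 7 phosphate buffer (10:1), 0 °C
Reagents that add atoms: none
Why: Oxidative cleavage of the 4-methoxybenzyl ether by DDQ (oxidation to the benzylic oxocarbenium ion, then hydrolysis) in buffered wet CH2Cl2 should leave the allylic silyl ether and the alkene untouched and free the primary alcohol for C–C coupling.

**Step 5**
Reactants: 7 methyl 2-(hydroxymethyl)acrylate
Product: 8 methyl 2-{[(tert-butoxycarbonyl)oxy]methyl}acrylate
Conditions: Boc2O, DMAP (cat.), CH2Cl2, 0 °C → rt
Reagents that add atoms: di-tert-butyl dicarbonate, CC(C)(C)OC(=O)OC(=O)OC(C)(C)C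
Why: DMAP-catalysed O-acylation of the primary allylic alcohol gives the Morita–Baylis–Hillman-type carbonate, an allyl donor whose ionisation releases CO2 and tert-butoxide.

**Step 6**
Reactants: 6 (E)-5-[(tert-butyldimethylsilyl)oxy]-3-methylpent-3-en-1-ol; 8 methyl 2-{[(tert-butoxycarbonyl)oxy]methyl}acrylate (2 equiv)
Product: 11 (5R)-5-[(2E)-4-[(tert-butyldimethylsilyl)oxy]-2-methylbut-2-en-1-yl]-3-methylideneoxolan-2-one, via aldehyde 9 (not isolated), via hydroxy ester 10 (not isolated)
Conditions: [Ir(cod)Cl]2 (2.5 mol %), (S)-SEGPHOS (5 mol %), 4-cyano-3-nitrobenzoic acid (10 mol %), Cs2CO3 (20 mol %), THF, 70 °C; then PPTS (cat.), PhMe, 50 °C to complete lactonisation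
Reagents that add atoms: none
Why: In this Krische-type transfer-hydrogenative 2-(alkoxycarbonyl)allylation, the cyclometallated π-allyliridium C,O-benzoate formed in the flask dehydrogenates alcohol 6 to aldehyde 9 and delivers the 2-(methoxycarbonyl)allyl group to one aldehyde face through a closed chair transition state under control of the bisphosphine, setting the (4R) carbinol of 10, which lactonises with loss of methanol.

**Step 7**
Reactants: 11 (5R)-5-[(2E)-4-[(tert-butyldimethylsilyl)oxy]-2-methylbut-2-en-1-yl]-3-methylideneoxolan-2-one
Product: 12 (5R)-5-[(2E)-4-hydroxy-2-methylbut-2-en-1-yl]-3-methylideneoxolan-2-one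
Conditions: HF·pyridine, pyridine, THF, 0 °C → rt
Reagents that add atoms: none
Why: Desilylation with buffered HF·pyridine is non-basic, so the α-methylene lactone (a Michael acceptor), the stereocentre and the alkene geometry should be preserved.

**Step 8**
Reactants: 12 (5R)-5-[(2E)-4-hydroxy-2-methylbut-2-en-1-yl]-3-methylideneoxolan-2-one; 13 2-methoxybenzene-1,3-diol (2-methoxyresorcinol, 3 equiv)
Product: 14 (5R)-5-[(2E)-4-(3-hydroxy-2-methoxyphenoxy)-2-methylbut-2-en-1-yl]-3-methylideneoxolan-2-one
Conditions: PPh3, DIAD (betaine preformed at 0 °C), THF, 0 °C → rt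
Reagents that add atoms: none
Why: In this Mitsunobu etherification the primary allylic alcohol is activated as its alkoxyphosphonium ion and displaced by the phenoxide at the unhindered CH2 (SN2′ attack would have to build a quaternary centre), and the excess of the symmetric diol, whose two hydroxyls are equivalent, should hold the reaction at the monoether.

**Step 9**
Reactants: 14 (5R)-5-[(2E)-4-(3-hydroxy-2-methoxyphenoxy)-2-methylbut-2-en-1-yl]-3-methylideneoxolan-2-one; 15 propiolic acid
Product: 16 2-methoxy-3-{[(2E)-3-methyl-4-[(2R)-4-methylidene-5-oxooxolan-2-yl]but-2-en-1-yl]oxy}phenyl prop-2-ynoate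
Conditions: DCC, DMAP (2 mol %), CH2Cl2, −10 → 0 °C
Reagents that add atoms: none
Why: Steglich-type carbodiimide esterification of the remaining phenol at low temperature should form the terminal ynoate without base-induced conjugate addition to it or to the methylene lactone.

**Step 10**
Reactants: 16 2-methoxy-3-{[(2E)-3-methyl-4-[(2R)-4-methylidene-5-oxooxolan-2-yl]but-2-en-1-yl]oxy}phenyl prop-2-ynoate
Product: 17 8-methoxy-7-{[(2E)-3-methyl-4-[(2R)-4-methylidene-5-oxooxolan-2-yl]but-2-en-1-yl]oxy}-2H-chromen-2-one
Conditions: Ph3PAuCl (5 mol %), AgSbF6 (5 mol %), premixed and filtered from AgCl, CH2Cl2, rt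
Reagents that add atoms: none
Why: Ph3PAu+ (cationic monovalent gold) binds the electron-poor alkyne of 16, the arene carbon ortho to the ester oxygen (the future C4a) attacks the alkyne terminus anti to gold, and proton loss from the arenium ion followed by protodeauration of the vinylgold species releases the catalyst and the C3=C4 double bond. The closest known reaction type is the gold-catalysed intramolecular hydroarylation of aryl alkynoates to coumarins, a Friedel–Crafts alkenylation. The pyranone ring closes in the 6-endo-dig mode, because the ester tether holds the alkyne terminus over the ortho carbon; no stereocentre is formed and the remote lactone stereocentre is not touched. Regioselectivity is secured by the substrate: the second ortho position carries the methoxy group, and the attacking carbon is para to the alkoxy donor and so is the most nucleophilic free site of the ring. Chemoselectivity requires gold to activate the ynoate and not the two alkenes or the allylic aryl ether: the alkyne is the better ligand for gold, neither alkene can reach it through a small-ring transition state, and a silver-free catalyst solution at room temperature should keep ionisation of the allylic ether slow.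

**Step 11**
Reactants: 17 8-methoxy-7-{[(2E)-3-methyl-4-[(2R)-4-methylidene-5-oxooxolan-2-yl]but-2-en-1-yl]oxy}-2H-chromen-2-one
Product: 18 8-methoxy-7-{[(2R,3R)-3-methyl-3-{[(2S)-4-methylidene-5-oxooxolan-2-yl]methyl}oxiran-2-yl]methoxy}-2H-chromen-2-one (CNP0318299.1)
Conditions: 1,2:4,5-di-O-isopropylidene-β-D-erythro-2,3-hexodiulo-2,6-pyranose (Shi ketone, 30 mol %), 2KHSO5·KHSO4·K2SO4, K2CO3, Bu4NHSO4 (cat.), MeCN–CH2(OMe)2 / aq. Na2B4O7 buffer, 0 °C
Reagents that add atoms: potassium peroxymonosulfate, [K+].[O-]S(=O)(=O)OO
Why: In this Shi asymmetric epoxidation the chiral dioxirane formed from the D-fructose-derived ketone and KHSO5 transfers oxygen through a spiro transition state to the electron-richest alkene, the trisubstituted (E)-olefin, on the face that gives the (2R,3R)-oxirane, while the electron-poor exocyclic methylene and the coumarin C3=C4 bond should not react with the electrophilic oxidant; the lactone centre is untouched and only its descriptor changes from R to S because the oxirane carbon raises the CIP rank of the side chain.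

**Compound list**

1 | but-3-yn-1-ol | C#CCCO | starting material
2 | 1-[(but-3-yn-1-yloxy)methyl]-4-methoxybenzene | C#CCCOCc1ccc(OC)cc1 | intermediate
3 | (E)-dimethyl{4-[(4-methoxybenzyl)oxy]-2-methylbut-1-en-1-yl}alane | C[Al](C)/C=C(\C)CCOCc1ccc(OC)cc1 | intermediate (not isolated)
4 | (E)-5-[(4-methoxybenzyl)oxy]-3-methylpent-2-en-1-ol | OC/C=C(\C)CCOCc1ccc(OC)cc1 | intermediate
5 | (E)-tert-butyl({5-[(4-methoxybenzyl)oxy]-3-methylpent-2-en-1-yl}oxy)dimethylsilane | CC(C)(C)[Si](C)(C)OC/C=C(\C)CCOCc1ccc(OC)cc1 | intermediate
6 | (E)-5-[(tert-butyldimethylsilyl)oxy]-3-methylpent-3-en-1-ol | CC(C)(C)[Si](C)(C)OC/C=C(\C)CCO | intermediate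
7 | methyl 2-(hydroxymethyl)acrylate | C=C(CO)C(=O)OC | starting material
8 | methyl 2-{[(tert-butoxycarbonyl)oxy]methyl}acrylate | C=C(COC(=O)OC(C)(C)C)C(=O)OC | intermediate
9 | (E)-5-[(tert-butyldimethylsilyl)oxy]-3-methylpent-3-enal | CC(C)(C)[Si](C)(C)OC/C=C(\C)CC=O | intermediate (not isolated)
10 | methyl (4R,6E)-8-[(tert-butyldimethylsilyl)oxy]-4-hydroxy-6-methyl-2-methylideneoct-6-enoate | C=C(C[C@H](O)C/C(C)=C/CO[Si](C)(C)C(C)(C)C)C(=O)OC | intermediate (not isolated)
11 | (5R)-5-[(2E)-4-[(tert-butyldimethylsilyl)oxy]-2-methylbut-2-en-1-yl]-3-methylideneoxolan-2-one | C=C1C[C@@H](C/C(C)=C/CO[Si](C)(C)C(C)(C)C)OC1=O | intermediate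
12 | (5R)-5-[(2E)-4-hydroxy-2-methylbut-2-en-1-yl]-3-methylideneoxolan-2-one | C=C1C[C@@H](C/C(C)=C/CO)OC1=O | intermediate
13 | 2-methoxybenzene-1,3-diol (2-methoxyresorcinol) | COc1c(O)cccc1O | starting material
14 | (5R)-5-[(2E)-4-(3-hydroxy-2-methoxyphenoxy)-2-methylbut-2-en-1-yl]-3-methylideneoxolan-2-one | C=C1C[C@@H](C/C(C)=C/COc2cccc(O)c2OC)OC1=O | intermediate
15 | propiolic acid | C#CC(=O)O | starting material
16 | 2-methoxy-3-{[(2E)-3-methyl-4-[(2R)-4-methylidene-5-oxooxolan-2-yl]but-2-en-1-yl]oxy}phenyl prop-2-ynoate | C=C1C[C@@H](C/C(C)=C/COc2cccc(OC(=O)C#C)c2OC)OC1=O | intermediate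
17 | 8-methoxy-7-{[(2E)-3-methyl-4-[(2R)-4-methylidene-5-oxooxolan-2-yl]but-2-en-1-yl]oxy}-2H-chromen-2-one | C=C1C[C@@H](C/C(C)=C/COc2ccc3ccc(=O)oc3c2OC)OC1=O | intermediate
18 | 8-methoxy-7-{[(2R,3R)-3-methyl-3-{[(2S)-4-methylidene-5-oxooxolan-2-yl]methyl}oxiran-2-yl]methoxy}-2H-chromen-2-one | C=C1C[C@@H](C[C@@]2(C)O[C@@H]2COc2ccc3ccc(=O)oc3c2OC)OC1=O | target

**Step count**

Total: 11 steps. Longest linear sequence: 10 steps (1 → 2 → 4 → 5 → 6 → 11 → 12 → 14 → 16 → 17 → 18); step 5 is a one-step side branch.

**Steps most likely to fail**

Step 10 (gold hydroarylation). The Lewis-acidic gold cation or residual silver may ionise or rearrange the allylic aryl ether, engage one of the alkenes, or be sequestered by the terminal alkyne as an unreactive acetylide, so that ring closure stalls or the side chain is lost. The fallback builds the pyranone ring before the sensitive side chain is present. It sets out from 13 and 12 and returns at 17. Von Pechmann condensation of 13 with malic acid in concentrated H2SO4 at about 100 °C (formylacetic acid is generated in the flask, and either of the two equivalent carbons ortho to one hydroxyl and para to the other reacts) should give 7-hydroxy-8-methoxy-2H-chromen-2-one F1. Mitsunobu etherification of F1 with allylic alcohol 12 (PPh3, DIAD, THF, 0 °C → rt) should then give 17, and the route continues with step 11.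

Step 6 (iridium allylation–lactonisation). The transient β,γ-unsaturated aldehyde may be isomerised into conjugation by the carbonate base at 70 °C, an iridium hydride may migrate the alkene, or discrimination of the aldehyde faces may be insufficient. The fallback sets out from 6 and returns at 11. Oxidation of 6 with Dess–Martin periodinane (NaHCO3, CH2Cl2, 0 °C) gives aldehyde 9, here isolated and used cold. Enantioselective propargylation with allenylboronic acid pinacol ester and a BINOL-derived chiral phosphoric acid of the TRIP type (the enantiomer that delivers the S alcohol; toluene, 4 Å MS, −20 °C) should give (4S,6E)-8-[(tert-butyldimethylsilyl)oxy]-6-methyloct-6-en-1-yn-4-ol F2. It has the same spatial arrangement as 10; the descriptor is S because the propargyl group ranks below the side chain. Palladium-catalysed cyclocarbonylation of this homopropargylic alcohol (PdCl2, PPh3, SnCl2, CO 7 atm, MeCN, 75 °C) should close the α-methylene lactone 11 with retention at the carbinol.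

Step 11 (Shi epoxidation). Oxygen transfer to the alkene, which is deactivated by the allylic aryloxy group, may be slow, so that the ketone is consumed by Baeyer–Villiger decomposition; the two lactones may be opened by the basic medium; or facial selectivity may be inadequate. The fallback sets the oxirane by reagent control on the allylic alcohol; it sets out from 12 and returns at 18. Sharpless asymmetric epoxidation of 12 (Ti(OiPr)4, D-(−)-diethyl tartrate, tBuOOH, 4 Å MS, CH2Cl2, −20 °C) should give (5S)-5-{[(2R,3R)-3-(hydroxymethyl)-2-methyloxiran-2-yl]methyl}-3-methylideneoxolan-2-one F3. Mitsunobu etherification of F3 with 7-hydroxy-8-methoxy-2H-chromen-2-one F1 (made from 13 as in the fallback to step 10; PPh3, DIAD, THF, 0 °C → rt) should give 18 directly.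

**Further compounds**

F1 | step 10 | 7-hydroxy-8-methoxy-2H-chromen-2-one | COc1c(O)ccc2ccc(=O)oc12
F2 | step 6 | (4S,6E)-8-[(tert-butyldimethylsilyl)oxy]-6-methyloct-6-en-1-yn-4-ol | C#CC[C@H](O)C/C(C)=C/CO[Si](C)(C)C(C)(C)C
F3 | step 11 | (5S)-5-{[(2R,3R)-3-(hydroxymethyl)-2-methyloxiran-2-yl]methyl}-3-methylideneoxolan-2-one | C=C1C[C@@H](C[C@@]2(C)O[C@@H]2CO)OC1=O
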